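**Retrosynthetic overview**

1. Target 22 comes from its tris-MOM ether 21 by acid cleavage of three MOM groups; both prenyl groups are already in place.
2. 21 is cut at O1–C8a and C4–C4a into aryne 19 (ring A, triple bond C4a≡C8a, released from silyl triflate 10) and the (S)-β-hydroxy ester 18 (ring B plus C2, C3, C4). Rings A and B are bought as benzenes; ring C is the only ring formed, and it is formed last.
3. Enabling feature: the C5 oxygen of ring A sits next to C4a, so it polarises the aryne (O1 adds at C8a, the carbanion appears at C4a). O1 and the C4 acyl carbon are 1,3-related in 18, so the carbanion meets the ester through a six-membered ring.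
4. 10 comes from resorcinol via the symmetric phenol 6, whose symmetry fixes the prenyl group at C6: MOM, C2 prenylation, C–H borylation/oxidation, bromination, retro-Brook/triflation.
5. 18 comes from isovanillin: MOM, Comins ortho-prenylation, Roskamp homologation, asymmetric transfer hydrogenation (sets C2).

Key step: step 10

Remark: the SMILES fixes C2 as (S) (O1 > ring B carbon > C3 > H); all three phenols are carried as MOM ethers because a free phenol would itself add to the aryne.

**Route**

Step 1
Reactants: 1 resorcinol (benzene-1,3-diol)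
Product: 2 1,3-bis(methoxymethoxy)benzene
Conditions: MOMCl (2.5 equiv), i-Pr2NEt, CH2Cl2, 0 °C → rt
Reagents that add atoms: chloromethyl methyl ether (MOMCl), COCCl
Why: Base-mediated O-alkylation of both phenols (MOM ether formation) installs the acetal groups that later serve as ortho directors and as acid-labile protection.

Step 2
Reactants: 2 1,3-bis(methoxymethoxy)benzene
Product: 4 1,3-bis(methoxymethoxy)-2-(3-methylbut-2-en-1-yl)benzene, via aryllithium 3 (not isolated)
Conditions: n-BuLi, THF, 0 °C; CuI (10 mol %), prenyl bromide, −78 °C → rt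
Reagents that add atoms: prenyl bromide (1-bromo-3-methylbut-2-ene), CC(C)=CCBr
Why: Directed ortho-metalation at the position between the two OMOM groups, followed by copper-catalysed SN2 allylation of the aryllithium, should place the prenyl group between the two oxygens.

Step 3
Reactants: 4 1,3-bis(methoxymethoxy)-2-(3-methylbut-2-en-1-yl)benzene
Product: 6 3,5-bis(methoxymethoxy)-4-(3-methylbut-2-en-1-yl)phenol, via arylboronate 5 (not isolated)
Conditions: [Ir(OMe)(cod)]2 (1.5 mol %), 4,4'-di-tert-butyl-2,2'-bipyridine (3 mol %), B2pin2, THF, 80 °C; then H2O2, aq NaOH, 0 °C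
Reagents that add atoms: bis(pinacolato)diboron, CC1(C)OB(OC1(C)C)B1OC(C)(C)C(C)(C)O1 (held only in 5); hydrogen peroxide, OO (the phenol oxygen of 6)
Why: Sterically controlled iridium-catalysed C–H borylation should touch only the one ring C–H that has no ortho substituent, and oxidation of the C–B bond in the same flask should give the symmetric phenol.

Step 4
Reactants: 6 3,5-bis(methoxymethoxy)-4-(3-methylbut-2-en-1-yl)phenol
Product: 7 2-bromo-3,5-bis(methoxymethoxy)-4-(3-methylbut-2-en-1-yl)phenol
Conditions: NBS (1.0 equiv), CH2Cl2, −78 °C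
Reagents that add atoms: N-bromosuccinimide, O=C1CCC(=O)N1Br
Why: Electrophilic aromatic bromination ortho to the free phenol, where the two open ring positions are equivalent and far more nucleophilic than the trisubstituted alkene, should give one monobromide.

Step 5
Reactants: 7 2-bromo-3,5-bis(methoxymethoxy)-4-(3-methylbut-2-en-1-yl)phenol
Product: 10 3,5-bis(methoxymethoxy)-4-(3-methylbut-2-en-1-yl)-2-(trimethylsilyl)phenyl trifluoromethanesulfonate, via silyl ether 8 (not isolated), via lithium phenoxide 9 (not isolated)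
Conditions: HMDS, THF, 65 °C, then evaporate; n-BuLi, THF, −100 → −78 °C; Tf2O, −100 → −78 °C
Reagents that add atoms: hexamethyldisilazane, C[Si](C)(C)N[Si](C)(C)C; trifluoromethanesulfonic anhydride, O=S(=O)(OS(=O)(=O)C(F)(F)F)C(F)(F)F
Why: O-silylation, bromine–lithium exchange and retro-Brook (1,3 O→C) silyl migration should give the ortho-silyl phenoxide, which is trapped as the triflate, the standard way to a Kobayashi aryne precursor.

Step 6
Reactants: 11 isovanillin (3-hydroxy-4-methoxybenzaldehyde)
Product: 12 4-methoxy-3-(methoxymethoxy)benzaldehyde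
Conditions: MOMCl, i-Pr2NEt, CH2Cl2, 0 °C → rt
Reagents that add atoms: chloromethyl methyl ether (MOMCl), COCCl
Why: MOM ether formation masks the phenol, which would otherwise quench the organolithiums and add to the aryne, and turns it into an ortho director for step 7.

Step 7
Reactants: 12 4-methoxy-3-(methoxymethoxy)benzaldehyde
Product: 16 4-methoxy-3-(methoxymethoxy)-2-(3-methylbut-2-en-1-yl)benzaldehyde, via amino alkoxide 13 (not isolated), via aryllithium 14 (not isolated), via prenylated amino alkoxide 15 (not isolated)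
Conditions: Me2NCH2CH2N(Me)Li (from the amine and n-BuLi), THF, −20 °C; n-BuLi (3 equiv), −20 °C; prenyl bromide (excess), −78 °C → rt; H2O
Reagents that add atoms: prenyl bromide (1-bromo-3-methylbut-2-ene), CC(C)=CCBr; lithium [2-(dimethylamino)ethyl](methyl)amide, [Li]N(C)CCN(C)C (held only in 13 to 15)
Why: Comins ortho-lithiation of an in situ α-amino alkoxide, in which the masked aldehyde and the OMOM group together direct lithiation to the carbon between them, followed by SN2 prenylation and release of the aldehyde on work-up, should give the 2-prenyl aldehyde.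

Step 8
Reactants: 16 4-methoxy-3-(methoxymethoxy)-2-(3-methylbut-2-en-1-yl)benzaldehyde
Product: 17 ethyl 3-[4-methoxy-3-(methoxymethoxy)-2-(3-methylbut-2-en-1-yl)phenyl]-3-oxopropanoate
Conditions: ethyl diazoacetate, SnCl2 (10 mol %), CH2Cl2, rt
Reagents that add atoms: ethyl diazoacetate, CCOC(=O)C=[N+]=[N-]
Why: Roskamp homologation, in which the Lewis-acid-activated aldehyde is attacked by the diazo carbon and a 1,2-hydride shift with loss of N2 follows, should give the β-keto ester.

Step 9
Reactants: 17 ethyl 3-[4-methoxy-3-(methoxymethoxy)-2-(3-methylbut-2-en-1-yl)phenyl]-3-oxopropanoate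
Product: 18 ethyl (3S)-3-hydroxy-3-[4-methoxy-3-(methoxymethoxy)-2-(3-methylbut-2-en-1-yl)phenyl]propanoate
Conditions: RuCl(p-cymene)[(S,S)-TsDPEN] (1 mol %), HCO2H/Et3N (5:2), 30 °C
Reagents that add atoms: none
Why: Noyori–Ikariya asymmetric transfer hydrogenation of an aryl ketone, in which the (S,S)-TsDPEN ligand should deliver hydride to the Re face through the CH/π-organised six-membered transition state, should set the (S) carbinol centre that becomes C2 while leaving the prenyl alkene and MOM ethers untouched; any residual (R) ester would be removed here on a chiral stationary phase.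

Step 10
Reactants: 10 3,5-bis(methoxymethoxy)-4-(3-methylbut-2-en-1-yl)-2-(trimethylsilyl)phenyl trifluoromethanesulfonate; 18 ethyl (3S)-3-hydroxy-3-[4-methoxy-3-(methoxymethoxy)-2-(3-methylbut-2-en-1-yl)phenyl]propanoate
Product: 21 (2S)-5,7-bis(methoxymethoxy)-2-[4-methoxy-3-(methoxymethoxy)-2-(3-methylbut-2-en-1-yl)phenyl]-6-(3-methylbut-2-en-1-yl)-2,3-dihydro-4H-chromen-4-one, via aryne 19 (not isolated), via aryl potassium 20 (not isolated)
Conditions: KF (3 equiv), 18-crown-6, THF, 0 °C → rt, 10 (1.3 equiv) added slowly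
Reagents that add atoms: none
Why: Proposed new method: fluoride should strip the silyl group of 10 and expel triflate to give aryne 19, the fluoride-activated carbinol oxygen of 18 should add to C8a, and the C4a carbanion 20 so formed should attack the ester carbonyl and expel ethoxide, so that the O1–C8a and C4–C4a bonds and ring C arise in one operation. The closest known reaction type is the aryne annulation of salicylate esters to xanthones (O-arylation, then acyl capture by the aryl anion), together with aryne insertion into O–C(=O) and N–C(=O) bonds; what is new is an aliphatic β-hydroxy ester as the 1,3-oxygen/acyl partner. Ring C closes by 6-exo-trig attack of the aryl carbanion on the ester C=O after the intermolecular C–O bond formation. No stereocentre is made: C2 comes from 18 and should keep its (S) configuration because its C–O bond is never broken. The step needs regioselective O-attack on an unsymmetrical aryne, and this is secured by the C5 OMOM group next to C4a, which by its inductive pull and the aryne distortion it causes makes C8a (flanked only by C8–H) the electrophilic terminus and puts the charge at C4a; both prenyl groups are out of reach of the aryne for an intramolecular ene reaction. Acyl capture must outrun protonation of 20 and base-induced loss of the C2 oxygen (E1cB in 18, retro-oxa-Michael in 21), which is why an aprotic medium, slow addition of 10 and a temperature at or below rt are chosen.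

Step 11
Reactants: 21 (2S)-5,7-bis(methoxymethoxy)-2-[4-methoxy-3-(methoxymethoxy)-2-(3-methylbut-2-en-1-yl)phenyl]-6-(3-methylbut-2-en-1-yl)-2,3-dihydro-4H-chromen-4-one
Product: 22 (2S)-5,7-dihydroxy-2-[3-hydroxy-4-methoxy-2-(3-methylbut-2-en-1-yl)phenyl]-6-(3-methylbut-2-en-1-yl)-2,3-dihydro-4H-chromen-4-one
Conditions: 3 M aq HCl, MeOH, 40 °C, short reaction time
Reagents that add atoms: none
Why: Acid-catalysed acetal exchange (MOM cleavage) in methanol should free the three phenols, with acid strength and time kept low so that the prenyl groups are not protonated into chromans and the C2–O1 bond, which mild acid does not open, keeps its configuration.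

**Compound list**

1 | resorcinol | Oc1cccc(O)c1 | starting material
2 | 1,3-bis(methoxymethoxy)benzene | COCOc1cccc(OCOC)c1 | intermediate
3 | [2,6-bis(methoxymethoxy)phenyl]lithium | COCOc1cccc(OCOC)c1[Li] | intermediate (not isolated)
4 | 1,3-bis(methoxymethoxy)-2-(3-methylbut-2-en-1-yl)benzene | COCOc1cccc(OCOC)c1CC=C(C)C | intermediate
5 | 2-[3,5-bis(methoxymethoxy)-4-(3-methylbut-2-en-1-yl)phenyl]-4,4,5,5-tetramethyl-1,3,2-dioxaborolane | COCOc1cc(B2OC(C)(C)C(C)(C)O2)cc(OCOC)c1CC=C(C)C | intermediate (not isolated)
6 | 3,5-bis(methoxymethoxy)-4-(3-methylbut-2-en-1-yl)phenol | COCOc1cc(O)cc(OCOC)c1CC=C(C)C | intermediate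
7 | 2-bromo-3,5-bis(methoxymethoxy)-4-(3-methylbut-2-en-1-yl)phenol | Oc1cc(OCOC)c(CC=C(C)C)c(OCOC)c1Br | intermediate
8 | [2-bromo-3,5-bis(methoxymethoxy)-4-(3-methylbut-2-en-1-yl)phenoxy]trimethylsilane | C[Si](C)(C)Oc1cc(OCOC)c(CC=C(C)C)c(OCOC)c1Br | intermediate (not isolated)
9 | lithium 3,5-bis(methoxymethoxy)-4-(3-methylbut-2-en-1-yl)-2-(trimethylsilyl)phenoxide | [Li]Oc1cc(OCOC)c(CC=C(C)C)c(OCOC)c1[Si](C)(C)C | intermediate (not isolated)
10 | 3,5-bis(methoxymethoxy)-4-(3-methylbut-2-en-1-yl)-2-(trimethylsilyl)phenyl trifluoromethanesulfonate | O=S(=O)(Oc1cc(OCOC)c(CC=C(C)C)c(OCOC)c1[Si](C)(C)C)C(F)(F)F | intermediate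
11 | isovanillin (3-hydroxy-4-methoxybenzaldehyde) | COc1ccc(C=O)cc1O | starting material
12 | 4-methoxy-3-(methoxymethoxy)benzaldehyde | COCOc1cc(C=O)ccc1OC | intermediate
13 | lithium {[2-(dimethylamino)ethyl](methyl)amino}[4-methoxy-3-(methoxymethoxy)phenyl]methanolate | COCOc1cc(C(O[Li])N(C)CCN(C)C)ccc1OC | intermediate (not isolated)
14 | C2-lithiated derivative of 13 | COCOc1c([Li])c(C(O[Li])N(C)CCN(C)C)ccc1OC | intermediate (not isolated)
15 | C2-prenylated derivative of 13 | COCOc1c(CC=C(C)C)c(C(O[Li])N(C)CCN(C)C)ccc1OC | intermediate (not isolated)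
16 | 4-methoxy-3-(methoxymethoxy)-2-(3-methylbut-2-en-1-yl)benzaldehyde | COCOc1c(CC=C(C)C)c(C=O)ccc1OC | intermediate
17 | ethyl 3-[4-methoxy-3-(methoxymethoxy)-2-(3-methylbut-2-en-1-yl)phenyl]-3-oxopropanoate | CCOC(=O)CC(=O)c1ccc(OC)c(OCOC)c1CC=C(C)C | intermediate
18 | ethyl (3S)-3-hydroxy-3-[4-methoxy-3-(methoxymethoxy)-2-(3-methylbut-2-en-1-yl)phenyl]propanoate | CCOC(=O)C[C@H](O)c1ccc(OC)c(OCOC)c1CC=C(C)C | intermediate
19 | 1,2-didehydro-3,5-bis(methoxymethoxy)-4-(3-methylbut-2-en-1-yl)benzene (aryne) | COCOC1=CC#CC(OCOC)=C1CC=C(C)C | intermediate (not isolated)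
20 | ethyl (3S)-3-[3,5-bis(methoxymethoxy)-4-(3-methylbut-2-en-1-yl)-2-potassiophenoxy]-3-[4-methoxy-3-(methoxymethoxy)-2-(3-methylbut-2-en-1-yl)phenyl]propanoate | CCOC(=O)C[C@H](Oc1cc(OCOC)c(CC=C(C)C)c(OCOC)c1[K])c1ccc(OC)c(OCOC)c1CC=C(C)C | intermediate (not isolated)
21 | (2S)-5,7-bis(methoxymethoxy)-2-[4-methoxy-3-(methoxymethoxy)-2-(3-methylbut-2-en-1-yl)phenyl]-6-(3-methylbut-2-en-1-yl)-2,3-dihydro-4H-chromen-4-one | COc1ccc([C@@H]2CC(=O)c3c(cc(OCOC)c(CC=C(C)C)c3OCOC)O2)c(CC=C(C)C)c1OCOC | intermediate
22 | (2S)-5,7-dihydroxy-2-[3-hydroxy-4-methoxy-2-(3-methylbut-2-en-1-yl)phenyl]-6-(3-methylbut-2-en-1-yl)-2,3-dihydro-4H-chromen-4-one | COc1ccc([C@@H]2CC(=O)c3c(cc(O)c(CC=C(C)C)c3O)O2)c(CC=C(C)C)c1O | target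

**Step count**

Total steps: 11. Longest linear sequence: 7 steps (resorcinol 1 to 22 through steps 1 to 5, 10 and 11).

**Steps most likely to fail**

Step 10 (proposed new method). Possible failures:
- protonation of the aryl anion before it reaches the ester, leaving an open aryl ether;
- loss of the aryne to oligomerisation or to an intermolecular ene reaction with a prenyl alkene;
- E1cB loss of the carbinol oxygen from 18;
- erosion of the C2 configuration by base-induced opening and reclosure of ring C in 21.

Fallback with known chemistry, setting out from 7 and 16 and coming back at 21: treatment of 7 with n-BuLi (2.2 equiv, THF, −78 °C) gives the dilithiated phenoxide F1, which is acylated by N-methoxy-N-methylacetamide to the acetophenone F2. Claisen–Schmidt condensation of F2 with 16 (KOH, EtOH, rt) gives the 2'-hydroxychalcone F3. NaOAc in refluxing EtOH closes ring C by oxa-Michael addition to the racemic flavanone F4. Preparative HPLC on a chiral stationary phase then gives 21.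

Step 8. Possible failures: 1,2-shift of the electron-rich aryl group instead of hydride in the diazonium betaine, or slow addition to the hindered, electron-rich aldehyde. Fallback from 16, coming back at 17: aldol addition of the lithium enolate of ethyl acetate (LDA, EtOAc, THF, −78 °C) gives the racemic β-hydroxy ester F5, and Dess–Martin oxidation (NaHCO3, CH2Cl2, rt) gives 17.

Step 3. Possible failures: hydroboration or isomerisation of the prenyl alkene by the iridium boryl/hydride species, or stalled C–H borylation. Fallback from 2, coming back at 6: the same borylation/oxidation is run on 2, which has no alkene, and gives through the arylboronate F6 the phenol F7. TIPSCl and imidazole in DMF give the silyl ether F8. n-BuLi in THF at 0 °C lithiates between the two OMOM groups (the bulky silyl ether does not direct) to give the aryllithium F9. CuI (10 mol %) and prenyl bromide give the prenylated silyl ether F10, and TBAF in THF releases 6.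

**Further compounds**

F1 | step 10 | lithium 2-lithio-3,5-bis(methoxymethoxy)-4-(3-methylbut-2-en-1-yl)phenoxide | [Li]Oc1cc(OCOC)c(CC=C(C)C)c(OCOC)c1[Li]
F2 | step 10 | 1-[6-hydroxy-2,4-bis(methoxymethoxy)-3-(3-methylbut-2-en-1-yl)phenyl]ethan-1-one | CC(=O)c1c(O)cc(OCOC)c(CC=C(C)C)c1OCOC
F3 | step 10 | (2E)-1-[6-hydroxy-2,4-bis(methoxymethoxy)-3-(3-methylbut-2-en-1-yl)phenyl]-3-[4-methoxy-3-(methoxymethoxy)-2-(3-methylbut-2-en-1-yl)phenyl]prop-2-en-1-one | COCOc1c(CC=C(C)C)c(/C=C/C(=O)c2c(O)cc(OCOC)c(CC=C(C)C)c2OCOC)ccc1OC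
F4 | step 10 | racemic 5,7-bis(methoxymethoxy)-2-[4-methoxy-3-(methoxymethoxy)-2-(3-methylbut-2-en-1-yl)phenyl]-6-(3-methylbut-2-en-1-yl)-2,3-dihydro-4H-chromen-4-one | COc1ccc(C2CC(=O)c3c(cc(OCOC)c(CC=C(C)C)c3OCOC)O2)c(CC=C(C)C)c1OCOC
F5 | step 8 | racemic ethyl 3-hydroxy-3-[4-methoxy-3-(methoxymethoxy)-2-(3-methylbut-2-en-1-yl)phenyl]propanoate | CCOC(=O)CC(O)c1ccc(OC)c(OCOC)c1CC=C(C)C
F6 | step 3 | 2-[3,5-bis(methoxymethoxy)phenyl]-4,4,5,5-tetramethyl-1,3,2-dioxaborolane | COCOc1cc(B2OC(C)(C)C(C)(C)O2)cc(OCOC)c1
F7 | step 3 | 3,5-bis(methoxymethoxy)phenol | COCOc1cc(O)cc(OCOC)c1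
F8 | step 3 | [3,5-bis(methoxymethoxy)phenoxy]tri(propan-2-yl)silane | COCOc1cc(O[Si](C(C)C)(C(C)C)C(C)C)cc(OCOC)c1
F9 | step 3 | {2,6-bis(methoxymethoxy)-4-[tri(propan-2-yl)silyloxy]phenyl}lithium | COCOc1cc(O[Si](C(C)C)(C(C)C)C(C)C)cc(OCOC)c1[Li]
F10 | step 3 | [3,5-bis(methoxymethoxy)-4-(3-methylbut-2-en-1-yl)phenoxy]tri(propan-2-yl)silane | COCOc1cc(O[Si](C(C)C)(C(C)C)C(C)C)cc(OCOC)c1CC=C(C)C
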